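## Retrosynthetic overview

1. The target ⇐ Luche reduction of the C7 enal, cross-metathesis on a C4 allyl group, and Mitsunobu esterification with inversion at C1 of an erythro epoxy alcohol made by OH-directed epoxidation.
2. The 11-membered carbocycle (first ring) ⇐ intramolecular Horner–Wadsworth–Emmons closure of C6=C7; the oxirane (second ring) is made on the finished macrocycle.
3. The C4 quaternary centre and the (E)-C2=C3 alkene ⇐ Claisen rearrangement of the vinyl ether of a C2 allylic alcohol, with C2→C4 chirality transfer through a chair transition state.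
4. The C1/C2 syn-diol ⇐ chelation-controlled addition of a dienyl Grignard (from pent-1-en-4-yne) to an α-PMBO aldehyde.
5. C1 ⇐ Felkin–Anh addition of an alkenyllithium (from pent-3-yn-1-ol) to (S)-glyceraldehyde acetonide, the only purchased stereocentre.

Assumption: ring atoms are numbered C1 (ester carbon), C2=C3, C4 (quaternary), C5, C6=C7 (C7 carries CH2OH), C8, C9, C10–C11 (epoxide, C11 carries CH3); (S)-glyceraldehyde acetonide is bought (made from L-ascorbic acid); the phosphonate-bearing carbon in 17–19 is an inconsequential epimer mixture.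

## Route

Step 1
Reactants: 1 pent-3-yn-1-ol
Product: 2 5-chloropent-2-yne
Conditions: PPh3, N-chlorosuccinimide, CH2Cl2, 0 → 23 °C
Reagents that add atoms: N-chlorosuccinimide, O=C1CCC(=O)N1Cl
Why: Appel-type chlorination of a primary alcohol through the alkoxyphosphonium salt gives a chloride that tolerates the later organometallic steps and serves as the C8 electrophile.

Step 2
Reactants: 2 5-chloropent-2-yne
Product: 4 (2E)-5-chloro-2-iodopent-2-ene, via alkenylzirconocene chloride 3 (not isolated)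
Conditions: Cp2Zr(H)Cl (1.5 equiv), THF, 50 °C; then I2, 0 °C
Reagents that add atoms: iodine, II
Why: Syn hydrozirconation under equilibrating conditions places zirconium on the methyl-bearing alkyne carbon, and iodinolysis with retention gives the (E)-2-iodoalkene that becomes C11=C10.

Step 3
Reactants: 4 (2E)-5-chloro-2-iodopent-2-ene, 5 (4S)-2,2-dimethyl-1,3-dioxolane-4-carbaldehyde
Product: 7 (1R,2E)-5-chloro-1-[(4S)-2,2-dimethyl-1,3-dioxolan-4-yl]-2-methylpent-2-en-1-ol, via alkenyllithium 6 (not isolated)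
Conditions: t-BuLi (2.1 equiv), Et2O, −78 °C; then 5, −78 °C; aq. NH4Cl
Reagents that add atoms: none
Why: Iodine–lithium exchange then Felkin–Anh (anti) addition to the α-alkoxy aldehyde sets the C1 carbinol as R under control of the dioxolane centre (about 4:1 expected, minor syn isomer removed by chromatography).

Step 4
Reactants: 7 (1R,2E)-5-chloro-1-[(4S)-2,2-dimethyl-1,3-dioxolan-4-yl]-2-methylpent-2-en-1-ol
Product: 8 (4S)-4-{(1R,2E)-5-chloro-1-[(4-methoxybenzyl)oxy]-2-methylpent-2-en-1-yl}-2,2-dimethyl-1,3-dioxolane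
Conditions: NaH, 4-methoxybenzyl bromide, DMF, 0 °C
Reagents that add atoms: 4-methoxybenzyl bromide, COc1ccc(CBr)cc1
Why: Williamson etherification installs a PMB ether that can chelate in step 7 and is removable oxidatively in step 12.

Step 5
Reactants: 8 (4S)-4-{(1R,2E)-5-chloro-1-[(4-methoxybenzyl)oxy]-2-methylpent-2-en-1-yl}-2,2-dimethyl-1,3-dioxolane
Product: 9 (2R,3E)-6-chloro-2-[(4-methoxybenzyl)oxy]-3-methylhex-3-enal
Conditions: H5IO6 (1.5 equiv), EtOAc, 23 °C; used crude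
Reagents that add atoms: none
Why: Periodic acid hydrolyses the terminal acetonide and cleaves the liberated glycol in one pot, turning the spent pool carbon into the C2 aldehyde without touching C1.

Step 6
Reactants: 10 pent-1-en-4-yne
Product: 12 (1E)-1-iodo-2-methylpenta-1,4-diene, via dienyl(dimethyl)alane 11 (not isolated)
Conditions: AlMe3 (2 equiv), Cp2ZrCl2 (0.25 equiv), CH2Cl2, 0 → 23 °C; then I2, THF, −30 °C
Reagents that add atoms: trimethylaluminium, C[Al](C)C; iodine, II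
Why: Zirconium-catalysed syn carboalumination of the terminal alkyne followed by iodinolysis fixes the trisubstituted alkene geometry (methyl cis to iodine) needed for the Claisen chirality transfer.

Step 7
Reactants: 12 (1E)-1-iodo-2-methylpenta-1,4-diene, 9 (2R,3E)-6-chloro-2-[(4-methoxybenzyl)oxy]-3-methylhex-3-enal
Product: 15 (4E,6R,7R,8E)-11-chloro-7-[(4-methoxybenzyl)oxy]-4,8-dimethylundeca-1,4,8-trien-6-ol, via dienyllithium 13 (not isolated), via dienylmagnesium bromide 14 (not isolated)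
Conditions: t-BuLi (2.1 equiv), Et2O, −78 °C; MgBr2·OEt2; then 9 premixed with MgBr2·OEt2, CH2Cl2, −78 °C; aq. NH4Cl
Reagents that add atoms: none
Why: Cram-chelate addition (magnesium bridging the carbonyl and PMB oxygens, attack anti to the alkenyl group) gives the syn (6R,7R) diol monoether, so the new C2 carbinol is set by C1.

Step 8
Reactants: 15 (4E,6R,7R,8E)-11-chloro-7-[(4-methoxybenzyl)oxy]-4,8-dimethylundeca-1,4,8-trien-6-ol, 16 diethyl {2-[methoxy(methyl)amino]-2-oxoethyl}phosphonate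
Product: 17 (5E,7R,8R,9E)-2-(diethoxyphosphoryl)-8-hydroxy-N-methoxy-7-[(4-methoxybenzyl)oxy]-N,6,10-trimethyltrideca-5,9,12-trienamide
Conditions: 16 (2.5 equiv), NaH (2.4 equiv), NaI (0.2 equiv), DMF, 0 → 65 °C
Reagents that add atoms: none
Why: SN2 alkylation of the soft phosphonate carbanion by the primary chloride (iodide-catalysed) attaches C7 and the future CH2OH carbon while leaving the free C2 hydroxyl untouched.

Step 9
Reactants: 17 (5E,7R,8R,9E)-2-(diethoxyphosphoryl)-8-hydroxy-N-methoxy-7-[(4-methoxybenzyl)oxy]-N,6,10-trimethyltrideca-5,9,12-trienamide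
Product: 19 (5E,7S,8E,10S)-2-(diethoxyphosphoryl)-N-methoxy-7-[(4-methoxybenzyl)oxy]-N,6,10-trimethyl-10-(2-oxoethyl)trideca-5,8,12-trienamide, via allyl vinyl ether 18 (not isolated)
Conditions: [Ir(cod)Cl]2 (2 mol %), Na2CO3 (0.6 equiv), vinyl acetate, PhMe, 100 °C; then 150 °C (sealed tube)
Reagents that add atoms: vinyl acetate, CC(=O)OC=C
Why: Transfer vinylation then Claisen rearrangement through a chair transition state with the C1-bearing group equatorial forms the C4–C5 bond, the (E)-C2=C3 alkene and the C4 quaternary centre as S by suprafacial transfer of the C2 (R) chirality.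

Step 10
Reactants: 19 (5E,7S,8E,10S)-2-(diethoxyphosphoryl)-N-methoxy-7-[(4-methoxybenzyl)oxy]-N,6,10-trimethyl-10-(2-oxoethyl)trideca-5,8,12-trienamide
Product: 20 (1S,2E,4S,6E,10E)-N-methoxy-1-[(4-methoxybenzyl)oxy]-N,4,11-trimethyl-4-(prop-2-en-1-yl)cycloundeca-2,6,10-triene-7-carboxamide
Conditions: LiCl, DBU, MeCN, 25 °C, syringe-pump addition to 1 mM
Reagents that add atoms: none
Why: Intramolecular Horner–Wadsworth–Emmons olefination under Masamune–Roush conditions closes the 11-membered ring at C6=C7 with the carbonyl trans to C5, which is also the ring-cis geometry the medium ring prefers.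

Step 11
Reactants: 20 (1S,2E,4S,6E,10E)-N-methoxy-1-[(4-methoxybenzyl)oxy]-N,4,11-trimethyl-4-(prop-2-en-1-yl)cycloundeca-2,6,10-triene-7-carboxamide
Product: 21 (1S,2E,4S,6E,10E)-1-[(4-methoxybenzyl)oxy]-4,11-dimethyl-4-(prop-2-en-1-yl)cycloundeca-2,6,10-triene-7-carbaldehyde
Conditions: i-Bu2AlH (1.3 equiv), THF, −78 °C; aq. potassium sodium tartrate
Reagents that add atoms: none
Why: Weinreb amide reduction stops at the chelated hemiaminal and gives the enal, which is inert to the next three steps and is reduced chemoselectively at the end.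

Step 12
Reactants: 21 (1S,2E,4S,6E,10E)-1-[(4-methoxybenzyl)oxy]-4,11-dimethyl-4-(prop-2-en-1-yl)cycloundeca-2,6,10-triene-7-carbaldehyde
Product: 22 (1S,2E,4S,6E,10E)-1-hydroxy-4,11-dimethyl-4-(prop-2-en-1-yl)cycloundeca-2,6,10-triene-7-carbaldehyde
Conditions: DDQ (1.2 equiv), CH2Cl2/pH 7 buffer, 0 °C
Reagents that add atoms: none
Why: Oxidative PMB cleavage (benzylic hydride abstraction, hemiacetal hydrolysis) frees the C1 hydroxyl under buffered conditions that spare the alkenes and the enal.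

Step 13
Reactants: 22 (1S,2E,4S,6E,10E)-1-hydroxy-4,11-dimethyl-4-(prop-2-en-1-yl)cycloundeca-2,6,10-triene-7-carbaldehyde
Product: 23 (1S,2E,4S,6E,10S,11S)-10,11-epoxy-1-hydroxy-4,11-dimethyl-4-(prop-2-en-1-yl)cycloundeca-2,6-diene-7-carbaldehyde
Conditions: VO(acac)2 (5 mol %), t-BuOOH (1.2 equiv), CH2Cl2, 0 °C
Reagents that add atoms: tert-butyl hydroperoxide, CC(C)(C)OO
Why: Hydroxyl-directed vanadium epoxidation picks the electron-rich trisubstituted C10=C11 alkene and, because of 1,2-allylic strain with the C11 methyl, delivers oxygen erythro to the C1 hydroxyl, setting 10S,11S from C1.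

Step 14
Reactants: 23 (1S,2E,4S,6E,10S,11S)-10,11-epoxy-1-hydroxy-4,11-dimethyl-4-(prop-2-en-1-yl)cycloundeca-2,6-diene-7-carbaldehyde, 24 3-methylbut-2-enoic acid
Product: 25 (1R,2E,4S,6E,10S,11R)-10,11-epoxy-7-formyl-4,11-dimethyl-4-(prop-2-en-1-yl)cycloundeca-2,6-dien-1-yl 3-methylbut-2-enoate
Conditions: 24 (3 equiv), PPh3, DIAD, PhMe, 0 → 23 °C
Reagents that add atoms: none
Why: Mitsunobu esterification displaces the allylic oxyphosphonium with clean SN2 inversion (no β-hydrogen for elimination, SN2' blocked by the neopentyl C3), turning the erythro alcohol into the threo (1R) senecioate.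

Step 15
Reactants: 25 (1R,2E,4S,6E,10S,11R)-10,11-epoxy-7-formyl-4,11-dimethyl-4-(prop-2-en-1-yl)cycloundeca-2,6-dien-1-yl 3-methylbut-2-enoate, 26 2-methylbut-3-en-2-ol
Product: 27 (1R,2E,4S,6E,10S,11R)-10,11-epoxy-7-formyl-4-[(2E)-4-hydroxy-4-methylpent-2-en-1-yl]-4,11-dimethylcycloundeca-2,6-dien-1-yl 3-methylbut-2-enoate
Conditions: 26 (10 equiv), second-generation Grubbs catalyst (10 mol %), CH2Cl2, 40 °C
Reagents that add atoms: none
Why: Olefin cross-metathesis engages only the terminal allyl group (the ring alkenes are hindered or electron-poor) and gives the (E)-alkene with the bulky tertiary carbinol partner.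

Step 16
Reactants: 27 (1R,2E,4S,6E,10S,11R)-10,11-epoxy-7-formyl-4-[(2E)-4-hydroxy-4-methylpent-2-en-1-yl]-4,11-dimethylcycloundeca-2,6-dien-1-yl 3-methylbut-2-enoate
Product: 28 (1R,2E,4S,6E,10S,11R)-10,11-epoxy-7-(hydroxymethyl)-4-[(2E)-4-hydroxy-4-methylpent-2-en-1-yl]-4,11-dimethylcycloundeca-2,6-dien-1-yl 3-methylbut-2-enoate
Conditions: NaBH4, CeCl3·7H2O, MeOH, −20 °C
Reagents that add atoms: none
Why: Luche 1,2-reduction converts the enal into the primary allylic alcohol without touching the senecioate, the epoxide or the alkenes.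

## Compound list

1 | pent-3-yn-1-ol | CC#CCCO | starting material
2 | 5-chloropent-2-yne | CC#CCCCl | intermediate
3 | chloro[(2E)-5-chloropent-2-en-2-yl]bis(cyclopentadienyl)zirconium (formed in situ) | C/C(=C\CCCl)[Zr](Cl)(C1C=CC=C1)C1C=CC=C1 | intermediate
4 | (2E)-5-chloro-2-iodopent-2-ene | C/C(I)=C\CCCl | intermediate
5 | (4S)-2,2-dimethyl-1,3-dioxolane-4-carbaldehyde | CC1(C)OC[C@H](O1)C=O | starting material
6 | [(2Z)-5-chloropent-2-en-2-yl]lithium (formed in situ) | C/C([Li])=C\CCCl | intermediate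
7 | (1R,2E)-5-chloro-1-[(4S)-2,2-dimethyl-1,3-dioxolan-4-yl]-2-methylpent-2-en-1-ol | CC1(C)OC[C@H](O1)[C@H](O)/C(C)=C/CCCl | intermediate
8 | (4S)-4-{(1R,2E)-5-chloro-1-[(4-methoxybenzyl)oxy]-2-methylpent-2-en-1-yl}-2,2-dimethyl-1,3-dioxolane | CC1(C)OC[C@H](O1)[C@H](OCc2ccc(OC)cc2)/C(C)=C/CCCl | intermediate
9 | (2R,3E)-6-chloro-2-[(4-methoxybenzyl)oxy]-3-methylhex-3-enal | O=C[C@H](OCc1ccc(OC)cc1)/C(C)=C/CCCl | intermediate
10 | pent-1-en-4-yne | C=CCC#C | starting material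
11 | dimethyl[(1E)-2-methylpenta-1,4-dien-1-yl]alumane (formed in situ) | C=CC/C(C)=C/[Al](C)C | intermediate
12 | (1E)-1-iodo-2-methylpenta-1,4-diene | C=CC/C(C)=C/I | intermediate
13 | [(1E)-2-methylpenta-1,4-dien-1-yl]lithium (formed in situ) | C=CC/C(C)=C/[Li] | intermediate
14 | bromo[(1E)-2-methylpenta-1,4-dien-1-yl]magnesium (formed in situ) | C=CC/C(C)=C/[Mg]Br | intermediate
15 | (4E,6R,7R,8E)-11-chloro-7-[(4-methoxybenzyl)oxy]-4,8-dimethylundeca-1,4,8-trien-6-ol | C=CC/C(C)=C/[C@@H](O)[C@H](OCc1ccc(OC)cc1)/C(C)=C/CCCl | intermediate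
16 | diethyl {2-[methoxy(methyl)amino]-2-oxoethyl}phosphonate | CCOP(=O)(CC(=O)N(C)OC)OCC | starting material
17 | (5E,7R,8R,9E)-2-(diethoxyphosphoryl)-8-hydroxy-N-methoxy-7-[(4-methoxybenzyl)oxy]-N,6,10-trimethyltrideca-5,9,12-trienamide | C=CC/C(C)=C/[C@@H](O)[C@H](OCc1ccc(OC)cc1)/C(C)=C/CCC(C(=O)N(C)OC)P(=O)(OCC)OCC | intermediate
18 | (5E,7R,8R,9E)-2-(diethoxyphosphoryl)-8-(ethenyloxy)-N-methoxy-7-[(4-methoxybenzyl)oxy]-N,6,10-trimethyltrideca-5,9,12-trienamide (formed in situ) | C=CC/C(C)=C/[C@@H](OC=C)[C@H](OCc1ccc(OC)cc1)/C(C)=C/CCC(C(=O)N(C)OC)P(=O)(OCC)OCC | intermediate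
19 | (5E,7S,8E,10S)-2-(diethoxyphosphoryl)-N-methoxy-7-[(4-methoxybenzyl)oxy]-N,6,10-trimethyl-10-(2-oxoethyl)trideca-5,8,12-trienamide | O=CC[C@](C)(CC=C)/C=C/[C@H](OCc1ccc(OC)cc1)/C(C)=C/CCC(C(=O)N(C)OC)P(=O)(OCC)OCC | intermediate
20 | (1S,2E,4S,6E,10E)-N-methoxy-1-[(4-methoxybenzyl)oxy]-N,4,11-trimethyl-4-(prop-2-en-1-yl)cycloundeca-2,6,10-triene-7-carboxamide | COc1ccc(CO[C@H]2/C=C/[C@@](C)(CC=C)C/C=C(/C(=O)N(C)OC)CC/C=C/2C)cc1 | intermediate
21 | (1S,2E,4S,6E,10E)-1-[(4-methoxybenzyl)oxy]-4,11-dimethyl-4-(prop-2-en-1-yl)cycloundeca-2,6,10-triene-7-carbaldehyde | COc1ccc(CO[C@H]2/C=C/[C@@](C)(CC=C)C/C=C(/C=O)CC/C=C/2C)cc1 | intermediate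
22 | (1S,2E,4S,6E,10E)-1-hydroxy-4,11-dimethyl-4-(prop-2-en-1-yl)cycloundeca-2,6,10-triene-7-carbaldehyde | O[C@H]1/C=C/[C@@](C)(CC=C)C/C=C(/C=O)CC/C=C/1C | intermediate
23 | (1S,2E,4S,6E,10S,11S)-10,11-epoxy-1-hydroxy-4,11-dimethyl-4-(prop-2-en-1-yl)cycloundeca-2,6-diene-7-carbaldehyde | O[C@H]1/C=C/[C@@](C)(CC=C)C/C=C(/C=O)CC[C@@H]2O[C@]21C | intermediate
24 | 3-methylbut-2-enoic acid | CC(C)=CC(=O)O | starting material
25 | (1R,2E,4S,6E,10S,11R)-10,11-epoxy-7-formyl-4,11-dimethyl-4-(prop-2-en-1-yl)cycloundeca-2,6-dien-1-yl 3-methylbut-2-enoate | CC(C)=CC(=O)O[C@@H]1/C=C/[C@@](C)(CC=C)C/C=C(/C=O)CC[C@@H]2O[C@]21C | intermediate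
26 | 2-methylbut-3-en-2-ol | C=CC(C)(C)O | starting material
27 | (1R,2E,4S,6E,10S,11R)-10,11-epoxy-7-formyl-4-[(2E)-4-hydroxy-4-methylpent-2-en-1-yl]-4,11-dimethylcycloundeca-2,6-dien-1-yl 3-methylbut-2-enoate | CC(C)=CC(=O)O[C@@H]1/C=C/[C@@](C)(C/C=C/C(C)(C)O)C/C=C(/C=O)CC[C@@H]2O[C@]21C | intermediate
28 | (1R,2E,4S,6E,10S,11R)-10,11-epoxy-7-(hydroxymethyl)-4-[(2E)-4-hydroxy-4-methylpent-2-en-1-yl]-4,11-dimethylcycloundeca-2,6-dien-1-yl 3-methylbut-2-enoate | CC(C)=CC(=O)O[C@@H]1/C=C/[C@@](C)(C/C=C/C(C)(C)O)C/C=C(/CO)CC[C@@H]2O[C@]21C | target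

## Step count and risks

Total step count: 16. Longest linear sequence: 15 (steps 1–5 and 7–16; step 6 is the side branch).

**Step 10, the 11-membered HWE ring closure.** Oligomerisation or a stalled closure of the strained triene ring is the main risk. The fallback sets out from 15 and comes back at 21, closing the ring one bond over (C7–C8) by β-keto ester alkylation. Johnson–Claisen rearrangement of 15 (MeC(OEt)3, cat. EtCO2H, 140 °C) gives ethyl (3S,4E,6S,7E)-10-chloro-6-[(4-methoxybenzyl)oxy]-3,7-dimethyl-3-(prop-2-en-1-yl)deca-4,7-dienoate F1. Crossed Claisen condensation with LiCH2CO2t-Bu (tert-butyl acetate, LiN(i-Pr)2, THF, −78 °C) gives tert-butyl (5S,6E,8S,9E)-12-chloro-8-[(4-methoxybenzyl)oxy]-5,9-dimethyl-3-oxo-5-(prop-2-en-1-yl)dodeca-6,9-dienoate F2. Intramolecular C-alkylation (NaI, Cs2CO3, MeCN, 60 °C, 2 mM) gives tert-butyl (1S,2E,4S,10E)-1-[(4-methoxybenzyl)oxy]-4,11-dimethyl-6-oxo-4-(prop-2-en-1-yl)cycloundeca-2,10-diene-7-carboxylate F3. NaBH4 (MeOH, 0 °C) gives tert-butyl (1S,2E,4S,10E)-6-hydroxy-1-[(4-methoxybenzyl)oxy]-4,11-dimethyl-4-(prop-2-en-1-yl)cycloundeca-2,10-diene-7-carboxylate F4. MsCl/Et3N then DBU gives tert-butyl (1S,2E,4S,6E,10E)-1-[(4-methoxybenzyl)oxy]-4,11-dimethyl-4-(prop-2-en-1-yl)cycloundeca-2,6,10-triene-7-carboxylate F5. i-Bu2AlH (CH2Cl2, −78 → 0 °C) gives [(1S,2E,4S,6E,10E)-1-[(4-methoxybenzyl)oxy]-4,11-dimethyl-4-(prop-2-en-1-yl)cycloundeca-2,6,10-trien-7-yl]methanol F6, and MnO2 (CH2Cl2) oxidises it to 21.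

**Step 14, the Mitsunobu inversion.** The carbinol sits between a fully substituted epoxide carbon and the ring alkene, so the bulky oxyphosphonium may not be displaced. The fallback sets out from 23 and comes back at 25 by separating activation from displacement. ClCH2SO2Cl and pyridine (CH2Cl2, 0 °C) give (1S,2E,4S,6E,10S,11R)-10,11-epoxy-7-formyl-4,11-dimethyl-4-(prop-2-en-1-yl)cycloundeca-2,6-dien-1-yl chloromethanesulfonate F7. This small sulfonate is displaced with inversion by caesium 3-methylbut-2-enoate (from 24 and Cs2CO3) with 18-crown-6 in PhMe at 60 °C to give 25.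

**Step 3, the Felkin–Anh addition.** Low anti selectivity or enolisation of the aldehyde would cost material at the start of the longest sequence. The fallback sets out from 6 (generated from 4 as in step 3) and comes back at 7 by acylation and chelation-controlled reduction. Commercial methyl (4S)-2,2-dimethyl-1,3-dioxolane-4-carboxylate F8 is converted (MeNHOMe·HCl, i-PrMgCl, THF, −20 °C) into (4S)-N-methoxy-N,2,2-trimethyl-1,3-dioxolane-4-carboxamide F9. Addition of 6 at −78 °C gives (2E)-5-chloro-1-[(4S)-2,2-dimethyl-1,3-dioxolan-4-yl]-2-methylpent-2-en-1-one F10. Zn(BH4)2 (Et2O, −30 °C) then reduces the zinc-chelated ketone from the less hindered face to the anti alcohol 7.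

## Further compounds

F1 | step 10 | ethyl (3S,4E,6S,7E)-10-chloro-6-[(4-methoxybenzyl)oxy]-3,7-dimethyl-3-(prop-2-en-1-yl)deca-4,7-dienoate | CCOC(=O)C[C@](C)(CC=C)/C=C/[C@H](OCc1ccc(OC)cc1)/C(C)=C/CCCl
F2 | step 10 | tert-butyl (5S,6E,8S,9E)-12-chloro-8-[(4-methoxybenzyl)oxy]-5,9-dimethyl-3-oxo-5-(prop-2-en-1-yl)dodeca-6,9-dienoate | CC(C)(C)OC(=O)CC(=O)C[C@](C)(CC=C)/C=C/[C@H](OCc1ccc(OC)cc1)/C(C)=C/CCCl
F3 | step 10 | tert-butyl (1S,2E,4S,10E)-1-[(4-methoxybenzyl)oxy]-4,11-dimethyl-6-oxo-4-(prop-2-en-1-yl)cycloundeca-2,10-diene-7-carboxylate | COc1ccc(CO[C@H]2/C=C/[C@@](C)(CC=C)CC(=O)C(C(=O)OC(C)(C)C)CC/C=C/2C)cc1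
F4 | step 10 | tert-butyl (1S,2E,4S,10E)-6-hydroxy-1-[(4-methoxybenzyl)oxy]-4,11-dimethyl-4-(prop-2-en-1-yl)cycloundeca-2,10-diene-7-carboxylate | COc1ccc(CO[C@H]2/C=C/[C@@](C)(CC=C)CC(O)C(C(=O)OC(C)(C)C)CC/C=C/2C)cc1
F5 | step 10 | tert-butyl (1S,2E,4S,6E,10E)-1-[(4-methoxybenzyl)oxy]-4,11-dimethyl-4-(prop-2-en-1-yl)cycloundeca-2,6,10-triene-7-carboxylate | COc1ccc(CO[C@H]2/C=C/[C@@](C)(CC=C)C/C=C(/C(=O)OC(C)(C)C)CC/C=C/2C)cc1
F6 | step 10 | [(1S,2E,4S,6E,10E)-1-[(4-methoxybenzyl)oxy]-4,11-dimethyl-4-(prop-2-en-1-yl)cycloundeca-2,6,10-trien-7-yl]methanol | COc1ccc(CO[C@H]2/C=C/[C@@](C)(CC=C)C/C=C(/CO)CC/C=C/2C)cc1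
F7 | step 14 | (1S,2E,4S,6E,10S,11R)-10,11-epoxy-7-formyl-4,11-dimethyl-4-(prop-2-en-1-yl)cycloundeca-2,6-dien-1-yl chloromethanesulfonate | O=S(=O)(CCl)O[C@H]1/C=C/[C@@](C)(CC=C)C/C=C(/C=O)CC[C@@H]2O[C@]21C
F8 | step 3 | methyl (4S)-2,2-dimethyl-1,3-dioxolane-4-carboxylate | CC1(C)OC[C@H](O1)C(=O)OC
F9 | step 3 | (4S)-N-methoxy-N,2,2-trimethyl-1,3-dioxolane-4-carboxamide | CC1(C)OC[C@H](O1)C(=O)N(C)OC
F10 | step 3 | (2E)-5-chloro-1-[(4S)-2,2-dimethyl-1,3-dioxolan-4-yl]-2-methylpent-2-en-1-one | CC1(C)OC[C@H](O1)C(=O)/C(C)=C/CCCl
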